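**Remark on the structure:** the SMILES is read as the (2R,3R), 2,3‑trans isomer of 2‑(2,5‑dihydroxy‑4‑methoxyphenyl)‑3,5,6,7‑tetramethoxychroman‑4‑one. In this route C3 is taken from L‑tartrate and C2 is set in the key step.

## Retrosynthetic overview

1. Cut C2–C1′. Ring B (2′‑OH, 4′‑OMe, 5′‑OH) is a 2‑methoxyhydroquinone bonded through C1′, i.e. the reduced adduct of a C2 radical at C5 of 2‑methoxy‑1,4‑benzoquinone 8. C2 (O1‑bound, β to C4=O) and the quinone carbon are both acceptor carbons, so the bond is made by decarboxylative radical coupling of acid 7.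
2. The chain C4(=O)–C3(OMe)–C2(O1)–CO2H of 7 is the skeleton of L‑tartaric acid. C3 (R) comes from the pool, one carboxyl becomes C4, and the other is the traceless radical handle on C2.
3. Ring C closes at C4–C4a by Friedel–Crafts acylation of aryloxysuccinic acid 6. O1–C2 comes from a Mitsunobu reaction of ring A (3,4,5‑trimethoxyphenol 4, bought) with mono‑O‑methyl tartrate 3.
4. Ring order: A bought, then C (step 4), then B attached as the quinone and reduced in the same flask (step 5). No phenol is ever protected.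

Key step: step 5

## Route

Step 1
Reactants: 1 dibenzyl L‑tartrate [dibenzyl (2R,3R)‑2,3‑dihydroxybutanedioate]
Product: 3 dibenzyl (2R,3R)‑2‑hydroxy‑3‑methoxybutanedioate, via stannylene acetal 2 (not isolated)
Conditions: Bu2SnO (1.05 equiv), toluene, reflux, Dean–Stark; then MeI (5 equiv), CsF (2 equiv), DMF, rt
Reagents that add atoms: iodomethane CI (the methyl group of 3); dibutyltin oxide CCCC[Sn](=O)CCCC (its Bu2Sn unit is held only in 2 and leaves again)
Why: CsF‑promoted O‑alkylation of a dibutylstannylene acetal stops cleanly after one alkylation, and because 1 is C2‑symmetric its two hydroxyls are equivalent, so a single mono‑ether should result with neither stereocentre touched.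

Step 2
Reactants: 3 dibenzyl (2R,3R)‑2‑hydroxy‑3‑methoxybutanedioate; 4 3,4,5‑trimethoxyphenol
Product: 5 dibenzyl (2R,3S)‑2‑methoxy‑3‑(3,4,5‑trimethoxyphenoxy)butanedioate
Conditions: PPh3, DIAD, toluene, 0 °C → rt
Reagents that add atoms: none
Why: Mitsunobu etherification of an α‑hydroxy ester with a phenol proceeds by SN2 inversion at the carbinol carbon (R → S, the future C2, whose configuration is later erased), while the methoxy‑bearing carbon (future C3, R) is not involved.

Step 3
Reactants: 5 dibenzyl (2R,3S)‑2‑methoxy‑3‑(3,4,5‑trimethoxyphenoxy)butanedioate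
Product: 6 (2R,3S)‑2‑methoxy‑3‑(3,4,5‑trimethoxyphenoxy)butanedioic acid
Conditions: H2 (1 atm), 10% Pd/C, EtOAc, rt
Reagents that add atoms: none
Why: hydrogenolysis of the two benzyl esters under neutral conditions should free the diacid without the β‑elimination of aryloxide or the epimerisation that a basic hydrolysis could cause, and the aryl ether is inert to it.

Step 4
Reactants: 6 (2R,3S)‑2‑methoxy‑3‑(3,4,5‑trimethoxyphenoxy)butanedioic acid
Product: 7 (2S,3R)‑3,5,6,7‑tetramethoxy‑4‑oxochromane‑2‑carboxylic acid (2,3‑trans)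
Conditions: Eaton's reagent (P2O5 in MeSO3H), 0 °C → rt, quenched on ice as soon as 6 is consumed
Reagents that add atoms: none
Why: intramolecular Friedel–Crafts acylation of an aryloxysuccinic acid is an established entry to 4‑oxochromane‑2‑carboxylic acids; the carboxyl β to the ether oxygen should close the six‑membered ring in preference to the five‑membered benzofuranone from the α‑carboxyl, the symmetric, strongly activated trimethoxyphenoxy ring offers two equivalent ortho positions, and no bond at either stereocentre is broken.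

Step 5
Reactants: 7 (2S,3R)‑3,5,6,7‑tetramethoxy‑4‑oxochromane‑2‑carboxylic acid; 8 2‑methoxy‑1,4‑benzoquinone
Product: 10 (2R,3R)‑2‑(2,5‑dihydroxy‑4‑methoxyphenyl)‑3,5,6,7‑tetramethoxychroman‑4‑one (CNP0150769.1), via alkylquinone 9 (not isolated)
Conditions: 8 (3 equiv), AgNO3 (0.2 equiv), (NH4)2S2O8 (1.5 equiv, added slowly), MeCN/H2O 1:1, 60 °C, Ar; then aq. Na2S2O4, 0 °C → rt
Reagents that add atoms: none
Why: Ag(II), made from Ag(I) and peroxydisulfate, oxidises the carboxylate of 7, CO2 is lost, and the nucleophilic α‑aryloxy C2 radical adds to C5 of 8, the β‑carbon of the enone whose carbonyl (C1) is not deactivated by vinylogous‑ester donation from the 2‑OMe group; oxidation and tautomerisation of the adduct radical give alkylquinone 9, which dithionite reduces to hydroquinone 10. The closest known reaction type is the silver/peroxydisulfate decarboxylative alkylation of quinones with α‑alkoxy and α‑aryloxy carboxylic acids (Minisci‑type radical alkylation of quinones). No ring is closed: the step forms the C2–C1′ bond between two acceptor carbons and brings in ring B at its final oxidation level. C2 is the new stereocentre: the planar radical keeps no memory of C2 of 7 and should be attacked anti to the vicinal C3–OMe group, which gives the 2,3‑trans (2R,3R) isomer, also the more stable diequatorial one, while C3 is not touched under these acidic conditions. The step needs site selectivity on the quinone (C5 over C6 and C3), which the methoxy group of 8 should secure, face selectivity at C2, which C3 should secure, and mono‑alkylation, which the excess of 8 should secure.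

## Compound list

1 | dibenzyl L‑tartrate, dibenzyl (2R,3R)‑2,3‑dihydroxybutanedioate | O=C(OCc1ccccc1)[C@H](O)[C@@H](O)C(=O)OCc1ccccc1 | starting material
2 | dibenzyl (4R,5R)‑2,2‑dibutyl‑1,3,2‑dioxastannolane‑4,5‑dicarboxylate (stannylene acetal) | O=C(OCc1ccccc1)[C@@H]2O[Sn](CCCC)(CCCC)O[C@H]2C(=O)OCc1ccccc1 | intermediate
3 | dibenzyl (2R,3R)‑2‑hydroxy‑3‑methoxybutanedioate | O=C(OCc1ccccc1)[C@H](O)[C@@H](OC)C(=O)OCc1ccccc1 | intermediate
4 | 3,4,5‑trimethoxyphenol | COc1cc(O)cc(OC)c1OC | starting material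
5 | dibenzyl (2R,3S)‑2‑methoxy‑3‑(3,4,5‑trimethoxyphenoxy)butanedioate | O=C(OCc1ccccc1)[C@@H](Oc1cc(OC)c(OC)c(OC)c1)[C@@H](OC)C(=O)OCc1ccccc1 | intermediate
6 | (2R,3S)‑2‑methoxy‑3‑(3,4,5‑trimethoxyphenoxy)butanedioic acid | OC(=O)[C@@H](Oc1cc(OC)c(OC)c(OC)c1)[C@@H](OC)C(=O)O | intermediate
7 | (2S,3R)‑3,5,6,7‑tetramethoxy‑4‑oxochromane‑2‑carboxylic acid | OC(=O)[C@H]1Oc2cc(OC)c(OC)c(OC)c2C(=O)[C@@H]1OC | intermediate
8 | 2‑methoxy‑1,4‑benzoquinone | COC1=CC(=O)C=CC1=O | starting material
9 | 2‑methoxy‑5‑[(2R,3R)‑3,5,6,7‑tetramethoxy‑4‑oxochroman‑2‑yl]cyclohexa‑2,5‑diene‑1,4‑dione | COC1=CC(=O)C(=CC1=O)[C@H]2Oc3cc(OC)c(OC)c(OC)c3C(=O)[C@@H]2OC | intermediate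
10 | (2R,3R)‑2‑(2,5‑dihydroxy‑4‑methoxyphenyl)‑3,5,6,7‑tetramethoxychroman‑4‑one (CNP0150769.1) | COc1cc(O)c([C@H]2Oc3cc(OC)c(OC)c(OC)c3C(=O)[C@@H]2OC)cc1O | target

## Step count and risks

Total step count: 5. Longest linear sequence: 5 steps (1 → 3 → 5 → 6 → 7 → 10).

**Step 5 (highest risk).** Several processes could divert the step:
- addition of the C2 radical at C6 of the quinone instead of C5;
- attack on both faces of the radical;
- oxidation of the radical to the oxocarbenium ion with loss of H‑3, giving the chromone;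
- tautomerisation of the quinone stage to a quinone methide and on to the flavone before it is reduced;
- oxidation of the electron‑rich ring A.

Fallback (sets out from 7, comes back at 10): the radical acceptor is replaced by an aryl nucleophile of fixed regiochemistry. Acid 7 would be esterified with N‑hydroxyphthalimide (DIC, cat. DMAP, CH2Cl2) to the redox‑active ester 1,3‑dioxoisoindolin‑2‑yl (2S,3R)‑3,5,6,7‑tetramethoxy‑4‑oxochromane‑2‑carboxylate F1. Commercial 2‑methoxyhydroquinone would be benzylated (BnBr, K2CO3, DMF) to 1,4‑bis(benzyloxy)‑2‑methoxybenzene F2, brominated para to the methoxy group (NBS, MeCN, 0 °C) to 1,4‑bis(benzyloxy)‑2‑bromo‑5‑methoxybenzene F3, and converted (n‑BuLi, THF, −78 °C; then ZnCl2) into [2,5‑bis(benzyloxy)‑4‑methoxyphenyl]zinc chloride F4. Nickel‑catalysed decarboxylative Negishi coupling of F1 with F4 (NiCl2·glyme, 4,4′‑di‑tert‑butyl‑2,2′‑bipyridine, THF/DMF, rt) should give (2R,3R)‑2‑[2,5‑bis(benzyloxy)‑4‑methoxyphenyl]‑3,5,6,7‑tetramethoxychroman‑4‑one F5, trans for the same reason as in step 5. Hydrogenolysis (H2, Pd/C, EtOAc) should then give 10.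

**Step 4.** Three processes could divert the step:
- closure of the five‑membered ring by the α‑carboxyl;
- loss of CO from the α‑methoxy acylium ion;
- acid‑catalysed enolisation at C3, which would erode the only pool‑derived stereocentre.

Fallback (sets out from 4, comes back at 7): the ketone is made first on a substrate without stereocentres and the ring is closed at O1–C2. Houben–Hoesch acylation of 4 with methoxyacetonitrile (ZnCl2, HCl gas, Et2O, 0 °C; then H2O, reflux) should give 1‑(2‑hydroxy‑4,5,6‑trimethoxyphenyl)‑2‑methoxyethan‑1‑one F6. Aldol condensation with glyoxylic acid followed by intramolecular oxa‑Michael addition (aq. NaOH/EtOH, rt; then acid) should give racemic trans‑3,5,6,7‑tetramethoxy‑4‑oxochromane‑2‑carboxylic acid F7. Resolution by preparative chiral SFC, or by crystallisation of a 1‑phenylethylammonium salt, would deliver 7.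

**Step 2.** Three processes could divert the step:
- β‑elimination of the activated alcohol to the methoxy‑butenedioate;
- N‑alkylation of the reduced azodicarboxylate;
- slow substitution at the hindered carbinol.

Fallback (sets out from 4, comes back at 6; it replaces steps 1–3): the ether is made by epoxide opening. Phenol 4 would open commercial diethyl (2R,3R)‑oxirane‑2,3‑dicarboxylate (CCOC(=O)[C@@H]1O[C@H]1C(=O)OCC) with a catalytic base (Cs2CO3, MeCN, 50 °C). SN2 inversion at either of the two equivalent carbons should give diethyl (2R,3S)‑2‑hydroxy‑3‑(3,4,5‑trimethoxyphenoxy)butanedioate F8. O‑Methylation (Ag2O, MeI, CH2Cl2, rt) should give diethyl (2R,3S)‑2‑methoxy‑3‑(3,4,5‑trimethoxyphenoxy)butanedioate F9, and saponification (LiOH, THF/H2O, 0 °C) should give 6.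

## Further compounds

F1 | step 5 | 1,3‑dioxoisoindolin‑2‑yl (2S,3R)‑3,5,6,7‑tetramethoxy‑4‑oxochromane‑2‑carboxylate | O=C(ON1C(=O)c2ccccc2C1=O)[C@H]3Oc4cc(OC)c(OC)c(OC)c4C(=O)[C@@H]3OC
F2 | step 5 | 1,4‑bis(benzyloxy)‑2‑methoxybenzene | COc1cc(OCc2ccccc2)ccc1OCc1ccccc1
F3 | step 5 | 1,4‑bis(benzyloxy)‑2‑bromo‑5‑methoxybenzene | COc1cc(OCc2ccccc2)c(Br)cc1OCc1ccccc1
F4 | step 5 | [2,5‑bis(benzyloxy)‑4‑methoxyphenyl]zinc chloride | COc1cc(OCc2ccccc2)c([Zn]Cl)cc1OCc1ccccc1
F5 | step 5 | (2R,3R)‑2‑[2,5‑bis(benzyloxy)‑4‑methoxyphenyl]‑3,5,6,7‑tetramethoxychroman‑4‑one | COc1cc(OCc2ccccc2)c([C@H]2Oc3cc(OC)c(OC)c(OC)c3C(=O)[C@@H]2OC)cc1OCc1ccccc1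
F6 | step 4 | 1‑(2‑hydroxy‑4,5,6‑trimethoxyphenyl)‑2‑methoxyethan‑1‑one | COCC(=O)c1c(O)cc(OC)c(OC)c1OC
F7 | step 4 | racemic trans‑3,5,6,7‑tetramethoxy‑4‑oxochromane‑2‑carboxylic acid (both enantiomers) | OC(=O)[C@H]1Oc2cc(OC)c(OC)c(OC)c2C(=O)[C@@H]1OC.OC(=O)[C@@H]1Oc2cc(OC)c(OC)c(OC)c2C(=O)[C@H]1OC
F8 | step 2 | diethyl (2R,3S)‑2‑hydroxy‑3‑(3,4,5‑trimethoxyphenoxy)butanedioate | CCOC(=O)[C@@H](Oc1cc(OC)c(OC)c(OC)c1)[C@@H](O)C(=O)OCC
F9 | step 2 | diethyl (2R,3S)‑2‑methoxy‑3‑(3,4,5‑trimethoxyphenoxy)butanedioate | CCOC(=O)[C@@H](Oc1cc(OC)c(OC)c(OC)c1)[C@@H](OC)C(=O)OCC
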